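# Dehydroglyasperin D by benzannulation of a prenylated cyclobutenone with an enynyl ynol ether

## Analysis of the target

Dehydroglyasperin D is an isoflav-3-ene: a 2H-chromene (rings A and C) whose C3 carries a 2,4-dihydroxyphenyl group (ring B). It has no stereocentre, and its one ring alkene, C3=C4, joins rings A and B into a stilbene-like system. Ring A is a benzene ring with five substituents and one hydrogen: C4a bears C4, C5 a methoxy group, C6 a prenyl group, C7 a methoxy group, C8 hydrogen and C8a the ring oxygen O1. Of its three phloroglucinol-type oxygens exactly one is unmethylated, and the prenyl group sits between the two methylated ones. A geometric demand is hidden in ring C: in any open-chain precursor the C3=C4 alkene must hold ring A and C2 cis, or O1 cannot reach C2. The sensitive groups are the prenyl alkene (acids, electrophiles, hydrogenation), the electron-rich chromene alkene (protonation gives a C4 cation stabilised by three oxygens, which a free 2'-hydroxyl could trap as a pterocarpan) and the free resorcinol of ring B, which oxidises readily as its phenoxide. The difficulty lies in ring A, because substitution on a phloroglucinol or 3,5-dimethoxyphenol core does not reliably tell C6 from C8 or one oxygen from the other two. The strategy rests on the sequence C8a(O)–C4a(C)–C5(OMe)–C6(prenyl)–C7(OMe)–C8(H): a vinylketene carrying prenyl and methoxy and a methyl ynol ether carrying the C4 arm give exactly this order when joined into a benzene ring, with the ketene oxygen as the single free hydroxyl.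

## Retrosynthetic reasoning

**26 to 25.** The last operation is the release of the two ring B phenols from their silyl ethers in 25. This keeps the oxidation-prone resorcinol masked to the end and makes the final step a non-acidic desilylation, which the chromene alkene and the prenyl group tolerate.

**25 to 24.** Ring C is opened at the O1–C2 bond. This is preferred to a cut at C3–C4, C4–C4a or C3–C1' because it is a carbon–oxygen bond at a primary allylic carbon and can be formed without acid. It reduces ring C to a C8a phenol and a Z allylic alcohol in 24. The forward closure must be a substitution at C2 by the ring A phenol under neutral conditions. The 2'-oxygen of ring B must stay blocked, because it could otherwise close a five-membered ring on the same carbon.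

**24 to 23.** The allylic hydroxyl is carried as an alkyl silyl ether, different in lability from the aryl silyl ethers of ring B, so that it can be freed alone. Phenol 23 then contains every carbon of the target.

**23 to 7 and 18 (key disconnection).** Ring A of 23 is cut across three bonds: C4a–C8a, C5–C6 and C8–C8a. This gives cyclobutenone 7, which holds C6, C7, C8 and C8a with prenyl and methoxy in place, and ynol ether 18, which holds C4a, C5 and the whole C4–C3–C2 arm with ring B. Any other disconnection of ring A leaves a polysubstituted arene to be functionalised regioselectively. This one builds the ring from two pieces of similar size, so the position of every substituent follows from their connectivity. The free hydroxyl at C8a comes from the ketene carbonyl without a protecting group, and no methylation has to choose between oxygens. The forward reaction must join the oxygen-free alkyne carbon to the ketene carbonyl carbon and must leave the Z alkene and three silyl ethers intact at 80–110 °C.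

**7 to 4 and 6; 4 to 1 and 2.** The four-membered ring of 7 is cut across C1–C2 and C3–C4 into ketene 6 (from acetone 5) and ynol ether 4. Ynol ether 4 is cut at its propargylic C–C bond into acetylide 3, made from acetal 1, and bromide 2. The polarity of the ynol ether fixes prenyl next to the carbonyl and methoxy at the far ring carbon.

**18 to 15 and 17.** The C4–C4a bond between the alkene and the alkyne is cut to alkenyl iodide 15 and alkynylzinc reagent 17, which comes from acetal 1 through acetylide 16. Putting the acid-sensitive ynol ether on last keeps its exposure short, and the coupling keeps the alkene geometry. The same two-carbon building block 1 thus supplies both the C7 methoxy carbon pair (through 4) and the C5 methoxy carbon pair (through 17).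

**15 to 14 to 9 and 10.** The iodoalkene is cut at the C3–C1' bond and the C4–I bond. Arylmagnesium bromide 11 (from 9, itself from 8) adds to the magnesium alkoxide 12 of propargyl alcohol 10. The alkoxide chelates magnesium in 13 and forces the anti mode of addition, and iodinolysis then gives 14. The Z geometry needed for ring C is therefore set in the step that forms the C3–C1' bond, from a three-carbon unit that already carries C2 and its oxygen.

## Alternatives that were turned down

**Alternative 1:** The target is traced to pterocarpan A1 by joining the 2'-oxygen to C4, and A1 is cut at C3–C1' and C4–O into chromene A2 and iodophenol A3.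
- **Forward key step:** a palladium-mediated Heck-type oxyarylation with a silver halide scavenger. The arylpalladium species from A3 adds across C3=C4 of A2 with the aryl group at C3, and the phenol captures C4 to close the cis-fused dihydrobenzofuran. The C4–O bond is then broken again to release the C3=C4 alkene.
- **For:** it is highly convergent and attaches ring B in one step. On this point it is stronger than the chosen route, which needs three steps to build the arm that carries ring B.
- **Against:** A2 already contains the whole ring A problem (one ring oxygen, two methoxy groups, prenyl at C6), and the key step does nothing to solve it. Two stereocentres are made only to be destroyed. In the cis-fused A1 the hydrogen at C3 and the oxygen at C4 are neither syn- nor antiperiplanar, so a concerted base elimination is poorly aligned. The ionising path through the C4 cation needs acid, under which reclosure to A1 is the favoured direction and the prenyl group is at risk.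
- **Comparison:** the chosen strategy gives up some convergence at ring B but sets the ring A pattern by construction and never passes through a C4 cation.

**Alternative 2:** Ring A is cut at C4a–C5 and traced to a pyranone that carries ring B and a prenylated β-keto ester chain, keto ester A5.
- **Forward key step:** base forms the extended enolate of A5, the pyranone carbon that becomes C4a attacks the ester carbonyl, and enolisation closes ring A as isoflavone A4.
- **For:** like the chosen route, it fixes the prenyl group at C6 by the connectivity of a chain, not by substitution on an arene. Both hydroxyls it liberates are the ones that must be methylated, so it is as strong as the chosen route on the ring A pattern.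
- **Against:** A4 is at the isoflavone oxidation level. After double methylation (the C5 hydroxyl is chelated to the C4 carbonyl) the carbonyl must be removed and the alkene moved from C2=C3 to C3=C4 by reduction and dehydration. The dehydration passes through the C4 cation next to a prenyl group. The most acidic site of A5 is the β-keto ester itself, so the productive extended enolate has to be formed as a polyanion. A5 also needs its own multi-step assembly.
- **Comparison:** the chosen strategy delivers ring A with both methoxy groups already in place and the arm at the right oxidation level, so only ring closure and deprotection follow.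

**Alternative 3:** Ring C is cut at C2–C3 and traced to stilbene A7, whose C8a oxygen carries a methoxymethyl group.
- **Forward key step:** a silyl triflate Lewis acid ionises the methoxymethyl ether to an aryloxymethyl cation. This attacks the stilbene carbon that bears ring B in a 6-endo closure, and loss of the proton at C3 from the C4 cation gives the dipivalate A6.
- **For:** ring C and the C3=C4 alkene form at the right oxidation level in one step, and A6 is one deprotection from the target. In the brevity of its endgame it is stronger than the chosen route.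
- **Against:** the arene of A7 must already carry one protected oxygen, two methoxy groups and the prenyl group in the right order, so the hardest problem is again left to earlier steps. A strong Lewis acid meets a prenyl alkene and a long-lived C4 cation stabilised by three oxygens, which invites cation–alkene and Friedel–Crafts side reactions. The final ester cleavage exposes the resorcinol as its phenoxide.
- **Comparison:** the chosen strategy closes ring C under neutral conditions and spends its risk on the step that solves ring A.

Key step: step 7

Remarks on the chemistry (assumptions):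
- The ring B phenols are carried as triisopropylsilyl ethers and the allylic alcohol as a tert-butyldimethylsilyl ether. The bulky aryl silyl groups resist oxygen-to-carbon silyl migration in the ortho-silyloxy arylmagnesium reagent and leave only the alkyl silyl ether labile to mild acid.
- Ketene is generated by pyrolysis of acetone and passed as a gas stream into the reaction flask.

## Route

**Step 1**
Reactants: 1 chloroacetaldehyde dimethyl acetal; 2 prenyl bromide
Product: 4 1-methoxy-5-methylhex-4-en-1-yne, via sodium methoxyacetylide 3 (not isolated)
Conditions: NaNH2 (3.0 equiv), liq. NH3, −33 °C; then 2 (1.3 equiv), Et2O, −50 → −33 °C; NH4Cl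
Reagents that add atoms: none
Why: Elimination of methanol and of HCl from the chloroacetal followed by deprotonation is the classical route to an alkali alkoxyacetylide, and SN2 alkylation at the primary carbon of the allylic bromide should give 4. Exactly three equivalents of amide leave no strong base to isomerise the skipped enyne.

**Step 2**
Reactants: 4 1-methoxy-5-methylhex-4-en-1-yne; 5 acetone
Product: 7 3-methoxy-2-(3-methylbut-2-enyl)cyclobut-2-en-1-one, via ketene 6 (not isolated)
Conditions: 5, hot-wire ketene generator (ca. 700 °C); gas stream into 4, MeCN, 0 °C → rt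
Reagents that add atoms: none
Why: Thermal [2+2] cycloaddition of ketene with an ynol ether, in which the oxygen-free alkyne carbon attacks the ketene carbonyl carbon, so prenyl ends next to the carbonyl and methoxy at C3. The isolated trisubstituted alkene is inert to ketene at this temperature.

**Step 3**
Reactants: 8 4-bromoresorcinol
Product: 9 1-bromo-2,4-bis(triisopropylsilyloxy)benzene
Conditions: TIPSCl (2.4 equiv), imidazole (5 equiv), DMF, rt → 40 °C
Reagents that add atoms: triisopropylsilyl chloride, CC(C)[Si](Cl)(C(C)C)C(C)C
Why: Standard imidazole-promoted O-silylation of both phenols.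

**Step 4**
Reactants: 9 1-bromo-2,4-bis(triisopropylsilyloxy)benzene; 10 propargyl alcohol
Product: 14 (Z)-2-[2,4-bis(triisopropylsilyloxy)phenyl]-3-iodoprop-2-en-1-ol, via arylmagnesium bromide 11 (not isolated), via chloromagnesium prop-2-ynoxide 12 (not isolated), via alkenylmagnesium chelate 13 (not isolated)
Conditions: 9, Mg, THF, 45 °C; separately 10, iPrMgCl (1.0 equiv), THF, 0 °C; combine (11 1.5 equiv), CuI (15 mol%), THF–toluene, rt → 40 °C; then I2, THF, −30 → 0 °C; aq. NH4Cl, Na2S2O3
Reagents that add atoms: iodine, II
Why: Copper-catalysed anti-carbomagnesiation of a propargylic magnesium alkoxide delivers the aryl group to the inner alkyne carbon and magnesium to the terminal carbon, where chelation by the alkoxide holds it cis to the CH2O group. Iodinolysis with retention should then give the Z iodoalkene, and pre-forming the alkoxide with iPrMgCl saves one equivalent of 11.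

**Step 5**
Reactants: 14 (Z)-2-[2,4-bis(triisopropylsilyloxy)phenyl]-3-iodoprop-2-en-1-ol
Product: 15 tert-butyl{[(Z)-2-[2,4-bis(triisopropylsilyloxy)phenyl]-3-iodoprop-2-enyl]oxy}dimethylsilane
Conditions: TBSCl (1.2 equiv), imidazole (2.5 equiv), CH2Cl2, 0 °C → rt
Reagents that add atoms: tert-butyldimethylsilyl chloride, CC(C)(C)[Si](C)(C)Cl
Why: Routine silylation of a primary allylic alcohol. The alkyl silyl ether is later removable by mild acid in the presence of the aryl silyl ethers.

**Step 6**
Reactants: 1 chloroacetaldehyde dimethyl acetal; 15 tert-butyl{[(Z)-2-[2,4-bis(triisopropylsilyloxy)phenyl]-3-iodoprop-2-enyl]oxy}dimethylsilane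
Product: 18 tert-butyl{[(Z)-2-[2,4-bis(triisopropylsilyloxy)phenyl]-5-methoxypent-2-en-4-ynyl]oxy}dimethylsilane, via lithium methoxyacetylide 16 (not isolated), via methoxyethynylzinc chloride 17 (not isolated)
Conditions: 1 (2.5 equiv), LiNEt2 (7.5 equiv, from Et2NH and n-BuLi), THF, −10 → 0 °C; ZnCl2 (5 equiv), 0 °C; then 15, Pd(PPh3)4 (5 mol%), THF, rt; chromatography on Et3N-deactivated silica
Reagents that add atoms: none
Why: Base-induced double elimination of the chloroacetal gives the lithium alkoxyacetylide, transmetalation gives the alkynylzinc chloride, and Negishi coupling with the alkenyl iodide should proceed with retention of the alkene geometry. Oxidative addition of zerovalent palladium into the C–I bond is fast at room temperature, and the ynol ether meets neither acid nor copper salts.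

**Step 7 (key step)**
Reactants: 7 3-methoxy-2-(3-methylbut-2-enyl)cyclobut-2-en-1-one; 18 tert-butyl{[(Z)-2-[2,4-bis(triisopropylsilyloxy)phenyl]-5-methoxypent-2-en-4-ynyl]oxy}dimethylsilane
Product: 23 2-{(Z)-2-[2,4-bis(triisopropylsilyloxy)phenyl]-3-(tert-butyldimethylsilyloxy)prop-1-enyl}-3,5-dimethoxy-4-(3-methylbut-2-enyl)phenol, via vinylketene 19 (not isolated), via vinylcyclobutenone 20 (not isolated), via dienylketene 21 (not isolated), via cyclohexadienone 22 (not isolated)
Conditions: 18 (1.2 equiv), 7 added over 2 h, toluene (0.2 M), 80 °C, then 110 °C, Ar, dark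
Reagents that add atoms: none
Why: Heating opens 7 by a four-electron conrotatory electrocyclic reaction to vinylketene 19, and the ynol ether 18, polarised by its methoxy group, adds with its oxygen-free carbon to the ketene carbonyl carbon and with its oxygen-bearing carbon to the ketene α-carbon in a regiospecific [2+2] cycloaddition that gives vinylcyclobutenone 20 (bonds C4a–C8a and C5–C6). A second four-electron ring opening turns 20 into dienylketene 21, whose thermal disrotatory 6π electrocyclisation forms C8–C8a and closes ring A as cyclohexadienone 22; tautomerisation gives phenol 23. The closest known reaction type is the Danheiser benzannulation of cyclobutenones with 1-alkoxyalkynes, of which this is a case with an alkenyl-substituted ynol ether. Ring A is thus closed in a six-electron electrocyclic mode from an acyclic triene and not by substitution on an arene, so the order C8a(OH), C4a(alkenyl), C5(OMe), C6(prenyl), C7(OMe), C8(H) follows from the connectivity of 7 and 18 alone. No stereocentre is present in 23 (the quaternary carbon of 20 is lost on ring opening), and the Z alkene of 18 takes no part in any pericyclic step and should be carried through unchanged. The selectivities needed are the regiochemistry of the [2+2] step, secured by the donor oxygen on the alkyne, and attack on the alkyne in preference to the two alkenes, secured by the much higher nucleophilicity of the ynol ether carbon and by the fully substituted, shielded far end of the enyne. The methyl ynol ether has no β-hydrogen in its alkyl group and so cannot lose an alkene to give a ketene at these temperatures. Keeping 18 in slight excess and feeding 7 slowly keeps the concentration of 19 low, which holds back acylation of the product phenol by 19 and dimerisation of 19.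

**Step 8**
Reactants: 23 2-{(Z)-2-[2,4-bis(triisopropylsilyloxy)phenyl]-3-(tert-butyldimethylsilyloxy)prop-1-enyl}-3,5-dimethoxy-4-(3-methylbut-2-enyl)phenol
Product: 24 2-{(Z)-2-[2,4-bis(triisopropylsilyloxy)phenyl]-3-hydroxyprop-1-enyl}-3,5-dimethoxy-4-(3-methylbut-2-enyl)phenol
Conditions: PPTS (0.2 equiv), MeOH–CH2Cl2, 0 °C → rt
Reagents that add atoms: none
Why: Acid-catalysed methanolysis cleaves a primary alkyl silyl ether far faster than aryl triisopropylsilyl ethers. If the allylic alcohol ionised under these conditions, capture by the neighbouring phenol would give 25, the product of the next step.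

**Step 9**
Reactants: 24 2-{(Z)-2-[2,4-bis(triisopropylsilyloxy)phenyl]-3-hydroxyprop-1-enyl}-3,5-dimethoxy-4-(3-methylbut-2-enyl)phenol
Product: 25 3-[2,4-bis(triisopropylsilyloxy)phenyl]-5,7-dimethoxy-6-(3-methylbut-2-enyl)-2H-chromene
Conditions: PPh3 (1.5 equiv), DIAD (1.5 equiv), THF (0.02 M), 0 °C → rt
Reagents that add atoms: none
Why: Intramolecular Mitsunobu etherification, in which the phenol is the pronucleophile and displaces the activated primary allylic oxygen in a 6-exo-tet closure that the Z geometry makes possible. The 2'-oxygen of ring B is silylated and cannot compete, and the neutral conditions spare the prenyl group and the chromene.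

**Step 10**
Reactants: 25 3-[2,4-bis(triisopropylsilyloxy)phenyl]-5,7-dimethoxy-6-(3-methylbut-2-enyl)-2H-chromene
Product: 26 dehydroglyasperin D
Conditions: TBAF (2.5 equiv), AcOH (2.5 equiv), THF, 0 °C, Ar
Reagents that add atoms: none
Why: Fluoride cleaves aryl silyl ethers rapidly at 0 °C. Buffering with AcOH keeps the resorcinol from standing as an oxidation-prone phenoxide, and no acid strong enough to protonate the C3=C4 alkene is present.

## Compound list

1 | chloroacetaldehyde dimethyl acetal (2-chloro-1,1-dimethoxyethane) | COC(CCl)OC | starting material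
2 | prenyl bromide (1-bromo-3-methylbut-2-ene) | CC(C)=CCBr | starting material
3 | sodium methoxyacetylide | [Na+].[C-]#COC | intermediate
4 | 1-methoxy-5-methylhex-4-en-1-yne | COC#CCC=C(C)C | intermediate
5 | acetone | CC(C)=O | starting material
6 | ketene (ethenone) | C=C=O | intermediate
7 | 3-methoxy-2-(3-methylbut-2-enyl)cyclobut-2-en-1-one | COC1=C(CC=C(C)C)C(=O)C1 | intermediate
8 | 4-bromoresorcinol (4-bromobenzene-1,3-diol) | Oc1ccc(Br)c(O)c1 | starting material
9 | 1-bromo-2,4-bis(triisopropylsilyloxy)benzene | Brc1ccc(O[Si](C(C)C)(C(C)C)C(C)C)cc1O[Si](C(C)C)(C(C)C)C(C)C | intermediate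
10 | propargyl alcohol (prop-2-yn-1-ol) | OCC#C | starting material
11 | [2,4-bis(triisopropylsilyloxy)phenyl]magnesium bromide | Br[Mg]c1ccc(O[Si](C(C)C)(C(C)C)C(C)C)cc1O[Si](C(C)C)(C(C)C)C(C)C | intermediate
12 | chloromagnesium prop-2-yn-1-olate | C#CCO[Mg]Cl | intermediate
13 | bromo{(Z)-2-[2,4-bis(triisopropylsilyloxy)phenyl]-3-(chloromagnesiooxy)prop-1-enyl}magnesium (magnesium on carbon cis to the CH2O group) | Br[Mg]/C=C(\CO[Mg]Cl)c1ccc(O[Si](C(C)C)(C(C)C)C(C)C)cc1O[Si](C(C)C)(C(C)C)C(C)C | intermediate
14 | (Z)-2-[2,4-bis(triisopropylsilyloxy)phenyl]-3-iodoprop-2-en-1-ol | I/C=C(\CO)c1ccc(O[Si](C(C)C)(C(C)C)C(C)C)cc1O[Si](C(C)C)(C(C)C)C(C)C | intermediate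
15 | tert-butyl{[(Z)-2-[2,4-bis(triisopropylsilyloxy)phenyl]-3-iodoprop-2-enyl]oxy}dimethylsilane | I/C=C(\CO[Si](C)(C)C(C)(C)C)c1ccc(O[Si](C(C)C)(C(C)C)C(C)C)cc1O[Si](C(C)C)(C(C)C)C(C)C | intermediate
16 | lithium methoxyacetylide | [Li]C#COC | intermediate
17 | (methoxyethynyl)zinc chloride | Cl[Zn]C#COC | intermediate
18 | tert-butyl{[(Z)-2-[2,4-bis(triisopropylsilyloxy)phenyl]-5-methoxypent-2-en-4-ynyl]oxy}dimethylsilane | COC#C/C=C(\CO[Si](C)(C)C(C)(C)C)c1ccc(O[Si](C(C)C)(C(C)C)C(C)C)cc1O[Si](C(C)C)(C(C)C)C(C)C | intermediate
19 | 3-methoxy-2-(3-methylbut-2-enyl)buta-1,3-dien-1-one (vinylketene) | C=C(OC)C(CC=C(C)C)=C=O | intermediate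
20 | 2-{(Z)-2-[2,4-bis(triisopropylsilyloxy)phenyl]-3-(tert-butyldimethylsilyloxy)prop-1-enyl}-3-methoxy-4-(1-methoxyethenyl)-4-(3-methylbut-2-enyl)cyclobut-2-en-1-one (racemic at C4) | O=C1C(/C=C(\CO[Si](C)(C)C(C)(C)C)c2ccc(O[Si](C(C)C)(C(C)C)C(C)C)cc2O[Si](C(C)C)(C(C)C)C(C)C)=C(OC)C1(CC=C(C)C)C(OC)=C | intermediate
21 | (3E)-2-{(Z)-2-[2,4-bis(triisopropylsilyloxy)phenyl]-3-(tert-butyldimethylsilyloxy)prop-1-enyl}-3,5-dimethoxy-4-(3-methylbut-2-enyl)hexa-1,3,5-trien-1-one (dienylketene) | O=C=C(/C=C(\CO[Si](C)(C)C(C)(C)C)c1ccc(O[Si](C(C)C)(C(C)C)C(C)C)cc1O[Si](C(C)C)(C(C)C)C(C)C)/C(OC)=C(\C(OC)=C)CC=C(C)C | intermediate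
22 | 2-{(Z)-2-[2,4-bis(triisopropylsilyloxy)phenyl]-3-(tert-butyldimethylsilyloxy)prop-1-enyl}-3,5-dimethoxy-4-(3-methylbut-2-enyl)cyclohexa-2,4-dien-1-one | O=C1CC(OC)=C(CC=C(C)C)C(OC)=C1/C=C(\CO[Si](C)(C)C(C)(C)C)c1ccc(O[Si](C(C)C)(C(C)C)C(C)C)cc1O[Si](C(C)C)(C(C)C)C(C)C | intermediate
23 | 2-{(Z)-2-[2,4-bis(triisopropylsilyloxy)phenyl]-3-(tert-butyldimethylsilyloxy)prop-1-enyl}-3,5-dimethoxy-4-(3-methylbut-2-enyl)phenol | COc1cc(O)c(/C=C(\CO[Si](C)(C)C(C)(C)C)c2ccc(O[Si](C(C)C)(C(C)C)C(C)C)cc2O[Si](C(C)C)(C(C)C)C(C)C)c(OC)c1CC=C(C)C | intermediate
24 | 2-{(Z)-2-[2,4-bis(triisopropylsilyloxy)phenyl]-3-hydroxyprop-1-enyl}-3,5-dimethoxy-4-(3-methylbut-2-enyl)phenol | COc1cc(O)c(/C=C(\CO)c2ccc(O[Si](C(C)C)(C(C)C)C(C)C)cc2O[Si](C(C)C)(C(C)C)C(C)C)c(OC)c1CC=C(C)C | intermediate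
25 | 3-[2,4-bis(triisopropylsilyloxy)phenyl]-5,7-dimethoxy-6-(3-methylbut-2-enyl)-2H-chromene | COc1cc2c(c(OC)c1CC=C(C)C)C=C(c1ccc(O[Si](C(C)C)(C(C)C)C(C)C)cc1O[Si](C(C)C)(C(C)C)C(C)C)CO2 | intermediate
26 | dehydroglyasperin D, 4-[5,7-dimethoxy-6-(3-methylbut-2-enyl)-2H-chromen-3-yl]benzene-1,3-diol | COc1cc2c(c(OC)c1CC=C(C)C)C=C(c1ccc(O)cc1O)CO2 | target

## Step count and least certain steps

Total step count: 10. Longest linear sequence: 8 steps (steps 3 to 10, from 8). The cyclobutenone branch (steps 1 and 2) joins at step 7.

**Step 7 (key step).** The most likely failures are three: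
- the vinylketene 19 is consumed by dimerisation or by acylation of the product phenol faster than it meets the hindered alkyne carbon, which is flanked by a cis silyloxymethyl group;
- the conjugated enynyl ynol ether polymerises thermally at 80–110 °C before it is intercepted;
- the product phenol adds slowly to the excess ynol ether.

The fallback runs the benzannulation with the simplest member of the alkoxyalkyne class and attaches the alkenyl arm afterwards by cross-coupling. It sets out from 3, 7 and 15 and returns at 23. Protonation of 3 with NH4Cl and distillation gives methoxyethyne F1. Heating F1 with 7 in a sealed tube should give 3,5-dimethoxy-4-(3-methylbut-2-enyl)phenol F2, whose two ortho positions are equivalent. Mono-iodination with N-iodosuccinimide at low temperature can therefore give only 2-iodo-3,5-dimethoxy-4-(3-methylbut-2-enyl)phenol F3. Miyaura borylation of 15 (B2pin2, PdCl2(dppf), KOPh) with retention gives tert-butyl{[(Z)-2-[2,4-bis(triisopropylsilyloxy)phenyl]-3-(4,4,5,5-tetramethyl-1,3,2-dioxaborolan-2-yl)prop-2-enyl]oxy}dimethylsilane F4. Suzuki–Miyaura coupling of F3 with F4 (Pd(OAc)2, SPhos, K3PO4, aqueous dioxane) rejoins the route at 23.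

**Step 4.** The ortho silyloxy group shields the aryl–metal bond, so transfer of the aryl group to the alkyne may be slow. Deprotonation of the alkyne C–H, homocoupling of the aryl group, or oxygen-to-carbon silyl migration in 11 on prolonged warming could then take over.

The fallback avoids the arylmagnesium reagent and builds the alkene from a dihalide whose geometry is set by anti addition. It sets out from 9 and 17 and returns at 18. Bromine adds anti to purchased ethyl propiolate F5 to give ethyl (E)-2,3-dibromoprop-2-enoate F6, in which the C3 bromine is cis to the ester. Palladium-catalysed coupling with 17 (Pd(PPh3)4) takes place at the more electrophilic, less hindered C3–Br bond and gives ethyl (E)-2-bromo-5-methoxypent-2-en-4-ynoate F7. Miyaura borylation of 9 (B2pin2, PdCl2(dppf), KOAc) gives 2-[2,4-bis(triisopropylsilyloxy)phenyl]-4,4,5,5-tetramethyl-1,3,2-dioxaborolane F8. Suzuki–Miyaura coupling of F7 with F8 gives ethyl (Z)-2-[2,4-bis(triisopropylsilyloxy)phenyl]-5-methoxypent-2-en-4-ynoate F9. Reduction with i-Bu2AlH at −78 °C gives (Z)-2-[2,4-bis(triisopropylsilyloxy)phenyl]-5-methoxypent-2-en-4-yn-1-ol F10, and silylation with TBSCl and imidazole gives 18.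

**Step 6.** The alkynylzinc reagent is made in the presence of diethylamine and lithium methoxide. Protonation of the reagent, zinc tied up as alkoxide or amide complexes, or hydration of the ynol ether during work-up and chromatography could each lower the conversion of the hindered iodide.

The fallback separates reagent preparation from the coupling and uses an isolated tin reagent under neutral, salt-free conditions. It sets out from 16 and 15 and returns at 18. Trapping 16 with Bu3SnCl gives tributyl(methoxyethynyl)stannane F11, which can be distilled. Stille coupling of F11 with 15 (Pd2(dba)3, AsPh3, THF, 50 °C) gives 18.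

**Step 1.** The acetylide may attack the tertiary end of the allylic bromide (SN2′ substitution), and the skipped enyne may undergo a base-induced prototropic shift to an allene or a conjugated isomer. Either would give isomers that are hard to separate from 4.

The fallback builds the prenyl group by metathesis from a symmetrical allyl group. It sets out from 3 and returns at 7. Alkylation of 3 with allyl bromide, for which both ends are equivalent, gives 1-methoxypent-4-en-1-yne F12. Cycloaddition with ketene 6 as in step 2 gives 3-methoxy-2-(prop-2-enyl)cyclobut-2-en-1-one F13. Cross-metathesis with excess 2-methylbut-2-ene (second-generation Grubbs catalyst, CH2Cl2, 40 °C) converts the allyl into the prenyl group and gives 7. The tetrasubstituted ring alkene is inert to metathesis.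

## Further compounds

F1 | step 7 | methoxyethyne | COC#C
F2 | step 7 | 3,5-dimethoxy-4-(3-methylbut-2-enyl)phenol | COc1cc(O)cc(OC)c1CC=C(C)C
F3 | step 7 | 2-iodo-3,5-dimethoxy-4-(3-methylbut-2-enyl)phenol | COc1cc(O)c(I)c(OC)c1CC=C(C)C
F4 | step 7 | tert-butyl{[(Z)-2-[2,4-bis(triisopropylsilyloxy)phenyl]-3-(4,4,5,5-tetramethyl-1,3,2-dioxaborolan-2-yl)prop-2-enyl]oxy}dimethylsilane | CC1(C)OB(/C=C(\CO[Si](C)(C)C(C)(C)C)c2ccc(O[Si](C(C)C)(C(C)C)C(C)C)cc2O[Si](C(C)C)(C(C)C)C(C)C)OC1(C)C
F5 | step 4 | ethyl propiolate | C#CC(=O)OCC
F6 | step 4 | ethyl (E)-2,3-dibromoprop-2-enoate | Br/C=C(/Br)C(=O)OCC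
F7 | step 4 | ethyl (E)-2-bromo-5-methoxypent-2-en-4-ynoate | COC#C/C=C(/Br)C(=O)OCC
F8 | step 4 | 2-[2,4-bis(triisopropylsilyloxy)phenyl]-4,4,5,5-tetramethyl-1,3,2-dioxaborolane | CC1(C)OB(c2ccc(O[Si](C(C)C)(C(C)C)C(C)C)cc2O[Si](C(C)C)(C(C)C)C(C)C)OC1(C)C
F9 | step 4 | ethyl (Z)-2-[2,4-bis(triisopropylsilyloxy)phenyl]-5-methoxypent-2-en-4-ynoate | COC#C/C=C(/c1ccc(O[Si](C(C)C)(C(C)C)C(C)C)cc1O[Si](C(C)C)(C(C)C)C(C)C)C(=O)OCC
F10 | step 4 | (Z)-2-[2,4-bis(triisopropylsilyloxy)phenyl]-5-methoxypent-2-en-4-yn-1-ol | COC#C/C=C(\CO)c1ccc(O[Si](C(C)C)(C(C)C)C(C)C)cc1O[Si](C(C)C)(C(C)C)C(C)C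
F11 | step 6 | tributyl(methoxyethynyl)stannane | CCCC[Sn](CCCC)(CCCC)C#COC
F12 | step 1 | 1-methoxypent-4-en-1-yne | COC#CCC=C
F13 | step 1 | 3-methoxy-2-(prop-2-enyl)cyclobut-2-en-1-one | COC1=C(CC=C)C(=O)C1
A1 | alternative 1 | (±)-cis-1,3-dimethoxy-2-(3-methylbut-2-enyl)-9-(triisopropylsilyloxy)pterocarpan (racemic, one enantiomer drawn) | COc1cc2OC[C@H]3c4ccc(O[Si](C(C)C)(C(C)C)C(C)C)cc4O[C@H]3c2c(OC)c1CC=C(C)C
A2 | alternative 1 | 5,7-dimethoxy-6-(3-methylbut-2-enyl)-2H-chromene | COc1cc2OCC=Cc2c(OC)c1CC=C(C)C
A3 | alternative 1 | 2-iodo-5-(triisopropylsilyloxy)phenol | Oc1cc(O[Si](C(C)C)(C(C)C)C(C)C)ccc1I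
A4 | alternative 2 | 5,7-dihydroxy-6-(3-methylbut-2-enyl)-2',4'-bis(triisopropylsilyloxy)isoflavone | Oc1cc2occ(-c3ccc(O[Si](C(C)C)(C(C)C)C(C)C)cc3O[Si](C(C)C)(C(C)C)C(C)C)c(=O)c2c(O)c1CC=C(C)C
A5 | alternative 2 | methyl 4-{5-[2,4-bis(triisopropylsilyloxy)phenyl]-4-oxo-4H-pyran-2-yl}-2-(3-methylbut-2-enyl)-3-oxobutanoate (racemic) | COC(=O)C(CC=C(C)C)C(=O)Cc1cc(=O)c(-c2ccc(O[Si](C(C)C)(C(C)C)C(C)C)cc2O[Si](C(C)C)(C(C)C)C(C)C)co1
A6 | alternative 3 | 2',4'-di-O-pivaloyldehydroglyasperin D | COc1cc2c(c(OC)c1CC=C(C)C)C=C(c1ccc(OC(=O)C(C)(C)C)cc1OC(=O)C(C)(C)C)CO2
A7 | alternative 3 | 4-{(E)-2-[2,4-dimethoxy-6-(methoxymethoxy)-3-(3-methylbut-2-enyl)phenyl]ethenyl}-1,3-phenylene bis(2,2-dimethylpropanoate) | COCOc1cc(OC)c(CC=C(C)C)c(OC)c1/C=C/c1ccc(OC(=O)C(C)(C)C)cc1OC(=O)C(C)(C)C
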